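**Retrosynthetic overview**

Numbering used throughout: ring A = C1(=CH2)-C2-C3(OH)-C4(Br)-C5(Me2)-C6(spiro). Ring B = C6-C7-C8-C9(OH)(CH2Cl)-C10(=O)-C11.
Endgame: the C3 carbinol comes from hydride reduction of a C3 α-bromo ketone, C1=CH2 from a C1 ketone, C9 from chelate-controlled chloromethylation of a C9 ketone. C10-O and the saturated C7-C8 and C11 positions come from two successive conjugate reductions of a spiro cyclohexadienone, and C4-Br from anti bromoacetoxylation of a C3=C4 alkene, resolved with a lipase.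
Key disconnection: achiral 5,5-dimethylspiro[5.5]undeca-3,7,10-triene-1,9-dione arises by oxidative dearomatisation of a 4-(1-hydroxycyclopent-3-enyl)phenol. The five-membered carbocycle C1-C5 takes in the arene ipso carbon C6 through a semipinacol 1,2-shift of C5 and becomes six-membered ring A.
Enabling feature: spiro C6 stands para to the oxygen-bearing C9 of ring B, which is the retron of a para-phenol dearomatisation. It also lies between sp2 C1 (a masked ketone, the migration origin) and quaternary C5 (the best migrating group), so one 1,2-shift makes the C5-C6 bond between two quaternary carbons.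
Ring order: ring B is bought as a benzene ring, the cyclopentene is closed by ring-closing metathesis, and it is enlarged to ring A in the key step.

Key step: step 5

Assumption: the lipase preference for the (3R)-ester (step 7) follows the usual model for this catalyst; if it is opposite, the unreacted ester is carried on.

Step 1
Reactants: 1 4-[(tert-butyldimethylsilyl)oxy]benzaldehyde; 2 prenyl bromide (1-bromo-3-methylbut-2-ene)
Product: 3 rac-1-{4-[(tert-butyldimethylsilyl)oxy]phenyl}-2,2-dimethylbut-3-en-1-ol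
Conditions: Zn dust, sat. aq NH4Cl/THF, 0 °C → rt
Reagents that add atoms: none
Why: Barbier prenylation, in which the allylzinc reacts through its γ-carbon in a cyclic transition state, so the 1,1-dimethylallyl carbinol forms and the future C5 with both methyl groups is in place; the carbinol centre is racemic and is oxidised next.

Step 2
Reactants: 3 rac-1-{4-[(tert-butyldimethylsilyl)oxy]phenyl}-2,2-dimethylbut-3-en-1-ol
Product: 4 1-{4-[(tert-butyldimethylsilyl)oxy]phenyl}-2,2-dimethylbut-3-en-1-one
Conditions: Dess–Martin periodinane, CH2Cl2, 0 °C → rt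
Reagents that add atoms: none
Why: Dess–Martin oxidation of a benzylic alcohol under neutral conditions that leave the aryl silyl ether and the terminal alkene untouched.

Step 3
Reactants: 4 1-{4-[(tert-butyldimethylsilyl)oxy]phenyl}-2,2-dimethylbut-3-en-1-one; 5 allylmagnesium bromide
Product: 6 rac-4-{4-[(tert-butyldimethylsilyl)oxy]phenyl}-3,3-dimethylhepta-1,6-dien-4-ol
Conditions: THF, −78 → 0 °C; sat. aq NH4Cl
Reagents that add atoms: none
Why: Grignard 1,2-addition, in which the allyl reagent reacts through a cyclic six-membered transition state and so adds even to this hindered, non-enolisable aryl ketone; the new carbinol centre (future C1) is racemic and is erased in step 5.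

Step 4
Reactants: 6 rac-4-{4-[(tert-butyldimethylsilyl)oxy]phenyl}-3,3-dimethylhepta-1,6-dien-4-ol
Product: 8 rac-4-(1-hydroxy-2,2-dimethylcyclopent-3-en-1-yl)phenol, via silyl-protected cyclopentenol 7 (not isolated)
Conditions: (H2IMes)(PCy3)Cl2Ru=CHPh (second-generation Grubbs catalyst, 3 mol %), CH2Cl2, 40 °C; then Bu4NF, THF, 0 °C
Reagents that add atoms: none
Why: Ring-closing metathesis to a cyclopentene, helped by the gem-dimethyl (Thorpe–Ingold) effect, followed by fluoride cleavage of the aryl silyl ether in the same flask, so that the acid-labile para-hydroxybenzylic tertiary alcohol is freed only just before use.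

Step 5
Reactants: 8 rac-4-(1-hydroxy-2,2-dimethylcyclopent-3-en-1-yl)phenol
Product: 9 5,5-dimethylspiro[5.5]undeca-3,7,10-triene-1,9-dione
Conditions: PhI(OAc)2 (1.1 equiv), (CF3)2CHOH, 0 °C, short contact time
Reagents that add atoms: none
Why: Ligand exchange of the phenol on PhI(OAc)2 and loss of PhI in the ionising solvent give a phenoxenium-type species with its positive charge on the para carbon C6, and the C1-C5 σ bond, aligned with that empty orbital, shifts from C1 to C6 while the C1 hydroxyl oxygen pushes and becomes the C1 ketone (semipinacol, Wagner–Meerwein 1,2-shift). The closest known reaction type is the oxidative Wagner–Meerwein transposition of 4-(1-hydroxyalkyl)phenols with trivalent-iodine reagents in fluorinated alcohols, which includes ring enlargement of 1-arylcycloalkanols. No ring is closed through a new tether: the cyclopentene C1-C5 takes in the former ipso carbon C6 by a suprafacial 1,2-shift and becomes six-membered ring A, while the flat arene becomes ring B as a cross-conjugated dienone, so the spiro centre and its bond to quaternary C5 arise in one event. No stereocentre is created, because C6 carries two identical arms and the carbinol centre is erased, which is why racemic 8 suffices. The step needs migration of C5 rather than C2, and this is secured because C5 is tertiary and allylic and carries positive charge in the bridged transition state better than the secondary C2. It also needs the shift to outrun solvent capture at C6 and acid ionisation of the carbinol, which the poorly nucleophilic (CF3)2CHOH, the low temperature and the short contact time secure.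

Step 6
Reactants: 9 5,5-dimethylspiro[5.5]undeca-3,7,10-triene-1,9-dione
Product: 10 rac-(3R*,4R*)-4-bromo-5,5-dimethyl-1,9-dioxospiro[5.5]undeca-7,10-dien-3-yl acetate
Conditions: N-bromoacetamide, LiOAc, AcOH, rt, dark
Reagents that add atoms: N-bromoacetamide CC(=O)NBr; acetic acid CC(=O)O
Why: Bromoacetoxylation by anti addition through a bromonium ion: only the isolated C3=C4 alkene is nucleophilic enough to react, and acetate opens the bromonium at C3, remote from quaternary C5, so Br sits on C4 trans to OAc; 9 is achiral, hence a racemate forms.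

Step 7
Reactants: 10 rac-(3R*,4R*)-4-bromo-5,5-dimethyl-1,9-dioxospiro[5.5]undeca-7,10-dien-3-yl acetate
Product: 11 (3R,4R)-4-bromo-3-hydroxy-5,5-dimethylspiro[5.5]undeca-7,10-diene-1,9-dione
Conditions: Amano lipase PS (Burkholderia cepacia), n-BuOH, MTBE, 35 °C, stopped just below half conversion
Reagents that add atoms: none
Why: Lipase-catalysed kinetic resolution by alcoholysis, in which the empirical size rule for secondary carbinols (large CHBr side, medium CH2 side) predicts faster cleavage of the (3R)-ester; this fixes the absolute configuration of C4 and of the temporary C3 centre under neutral conditions that spare the 4-acyl dienone.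

Step 8
Reactants: 11 (3R,4R)-4-bromo-3-hydroxy-5,5-dimethylspiro[5.5]undeca-7,10-diene-1,9-dione
Product: 12 (3R,4R)-4-bromo-3-[(tert-butyldimethylsilyl)oxy]-5,5-dimethylspiro[5.5]undeca-7,10-diene-1,9-dione
Conditions: TBSOTf, 2,6-lutidine, CH2Cl2, −78 → 0 °C
Reagents that add atoms: tert-butyldimethylsilyl triflate CC(C)(C)[Si](C)(C)OS(=O)(=O)C(F)(F)F
Why: Silylation with a silyl triflate and a hindered base protects the β-hydroxy ketone against retro-aldol and elimination, and adds a second large equatorial group that locks the chair of ring A.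

Step 9
Reactants: 12 (3R,4R)-4-bromo-3-[(tert-butyldimethylsilyl)oxy]-5,5-dimethylspiro[5.5]undeca-7,10-diene-1,9-dione
Product: 14 (3R,4R,6S)-4-bromo-3-[(tert-butyldimethylsilyl)oxy]-5,5-dimethylspiro[5.5]undec-10-ene-1,9-dione, via silyl dienol ether 13 (not isolated)
Conditions: Cu(OAc)2·H2O (5 mol %), DTBM-SEGPHOS (5.5 mol %; matched enantiomer), (EtO)2MeSiH, toluene, −20 °C; then 1 M aq HCl, THF, 0 °C
Reagents that add atoms: none
Why: Copper hydride catalysed asymmetric conjugate reduction, the known desymmetrisation of 4,4-disubstituted cyclohexadienones: with Br and OTBS equatorial, hydride comes anti to C5 and should reach C7, the arm that is axial on ring A and trans to Br, because C11 is screened by the eclipsed C1=O on one face and by both methyl groups on the other; the matched ligand reinforces this choice, which sets C6, and the silyl dienol ether blocks a second reduction.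

Step 10
Reactants: 14 (3R,4R,6S)-4-bromo-3-[(tert-butyldimethylsilyl)oxy]-5,5-dimethylspiro[5.5]undec-10-ene-1,9-dione
Product: 16 (3R,4R,6S,10R)-4-bromo-3-[(tert-butyldimethylsilyl)oxy]-10-hydroxy-5,5-dimethylspiro[5.5]undecane-1,9-dione, via C10 hydroperoxide 15 (not isolated)
Conditions: Mn(dpm)3 (10 mol %), PhSiH3, O2 (1 atm), i-PrOH/CH2Cl2, 0 °C; then P(OEt)3
Reagents that add atoms: dioxygen O=O
Why: Mukaiyama-type reductive α-hydroxylation of an enone (hydrogen-atom transfer to C11, capture of the C10 radical by O2, phosphite reduction) places H on C11 and O on C10 regiospecifically; O2 should approach anti to C1, which is axial on ring B, giving the equatorial (10R)-alcohol that steers step 11 and is erased in step 14.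

Step 11
Reactants: 16 (3R,4R,6S,10R)-4-bromo-3-[(tert-butyldimethylsilyl)oxy]-10-hydroxy-5,5-dimethylspiro[5.5]undecane-1,9-dione
Product: 18 (3R,4R,6S,9S,10R)-4-bromo-3-[(tert-butyldimethylsilyl)oxy]-9-(chloromethyl)-5,5-dimethyl-9,10-bis[(trimethylsilyl)oxy]spiro[5.5]undecan-1-one, via bis(chloromagnesium) alkoxide 17 (not isolated)
Conditions: ICH2Cl, i-PrMgCl·LiCl, THF, −78 °C; then TMSOTf, 2,6-lutidine, −78 → 0 °C
Reagents that add atoms: chloroiodomethane ClCI; trimethylsilyl triflate C[Si](C)(C)OS(=O)(=O)C(F)(F)F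
Why: Chelate-controlled (Cram chelate) 1,2-addition of the magnesium carbenoid ClCH2MgCl: only the open C9 ketone reacts because C1 is flanked by quaternary C6, and magnesium bridges the equatorial C10 alkoxide and C9=O so that attack comes from the side of the axial C10-H (equatorial attack), giving equatorial CH2Cl and axial C9-O (9S); silylation in the same flask prevents epoxide closure.

Step 12
Reactants: 18 (3R,4R,6S,9S,10R)-4-bromo-3-[(tert-butyldimethylsilyl)oxy]-9-(chloromethyl)-5,5-dimethyl-9,10-bis[(trimethylsilyl)oxy]spiro[5.5]undecan-1-one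
Product: 19 (3R,4R,6R,9S,10R)-4-bromo-3-[(tert-butyldimethylsilyl)oxy]-9-(chloromethyl)-5,5-dimethyl-1-methylidene-9,10-bis[(trimethylsilyl)oxy]spiro[5.5]undecane
Conditions: Cp2Ti(μ-Cl)(μ-CH2)AlMe2 (Tebbe reagent), pyridine, toluene/THF, −40 °C → rt
Reagents that add atoms: Tebbe reagent C[Al-]1(C)C[Ti]([Cl+]1)(C2C=CC=C2)C3C=CC=C3
Why: Tebbe methylenation, in which the non-basic titanium methylidene converts hindered, enolisable ketones next to quaternary carbons without β-elimination of the C3 silyloxy group and without touching C-Br, C-Cl or the silyl ethers.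

Step 13
Reactants: 19 (3R,4R,6R,9S,10R)-4-bromo-3-[(tert-butyldimethylsilyl)oxy]-9-(chloromethyl)-5,5-dimethyl-1-methylidene-9,10-bis[(trimethylsilyl)oxy]spiro[5.5]undecane
Product: 20 (3R,4R,6R,9S,10R)-4-bromo-9-(chloromethyl)-5,5-dimethyl-1-methylidenespiro[5.5]undecane-3,9,10-triol
Conditions: HF·pyridine, pyridine/THF, 0 °C → rt
Reagents that add atoms: none
Why: Global fluoride desilylation in a buffered, non-basic medium, so neither halohydrin closes to an epoxide and the exocyclic alkene stays in place.

Step 14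
Reactants: 20 (3R,4R,6R,9S,10R)-4-bromo-9-(chloromethyl)-5,5-dimethyl-1-methylidenespiro[5.5]undecane-3,9,10-triol
Product: 21 (4R,6R,9S)-4-bromo-9-(chloromethyl)-9-hydroxy-5,5-dimethyl-1-methylidenespiro[5.5]undecane-3,10-dione
Conditions: IBX (3 equiv), DMSO, rt
Reagents that add atoms: none
Why: IBX oxidation of both secondary alcohols, a reagent that turns 1,2-diols into α-ketols without C-C cleavage; its neutral medium should neither epimerise C4-Br nor move the C1 alkene into conjugation.

Step 15
Reactants: 21 (4R,6R,9S)-4-bromo-9-(chloromethyl)-9-hydroxy-5,5-dimethyl-1-methylidenespiro[5.5]undecane-3,10-dione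
Product: 22 (3S,4R,6R,9S)-4-bromo-9-(chloromethyl)-3,9-dihydroxy-5,5-dimethyl-1-methylidenespiro[5.5]undecan-10-one (CNP0273087.1)
Conditions: NaBH4, CH2Cl2/MeOH, −78 °C
Reagents that add atoms: none
Why: Chemo- and diastereoselective borohydride reduction: the C3 α-bromo ketone is more electrophilic and less hindered than the C10 ketone, which lies between quaternary C9 and neopentyl C11, and axial attack at C3 is blocked by the axial C5 methyl, so hydride enters equatorially and gives the axial alcohol cis to the equatorial bromine (3S).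

**Compound list**

1 | 4-[(tert-butyldimethylsilyl)oxy]benzaldehyde | O=Cc1ccc(O[Si](C)(C)C(C)(C)C)cc1 | starting material
2 | prenyl bromide | CC(C)=CCBr | starting material
3 | rac-1-{4-[(tert-butyldimethylsilyl)oxy]phenyl}-2,2-dimethylbut-3-en-1-ol (racemic) | OC(c1ccc(O[Si](C)(C)C(C)(C)C)cc1)C(C)(C)C=C | intermediate
4 | 1-{4-[(tert-butyldimethylsilyl)oxy]phenyl}-2,2-dimethylbut-3-en-1-one | O=C(c1ccc(O[Si](C)(C)C(C)(C)C)cc1)C(C)(C)C=C | intermediate
5 | allylmagnesium bromide | C=CC[Mg]Br | starting material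
6 | rac-4-{4-[(tert-butyldimethylsilyl)oxy]phenyl}-3,3-dimethylhepta-1,6-dien-4-ol (racemic) | C=CCC(O)(c1ccc(O[Si](C)(C)C(C)(C)C)cc1)C(C)(C)C=C | intermediate
7 | rac-1-{4-[(tert-butyldimethylsilyl)oxy]phenyl}-2,2-dimethylcyclopent-3-en-1-ol (racemic, not isolated) | OC1(CC=CC1(C)C)c1ccc(O[Si](C)(C)C(C)(C)C)cc1 | intermediate
8 | rac-4-(1-hydroxy-2,2-dimethylcyclopent-3-en-1-yl)phenol (racemic) | OC1(CC=CC1(C)C)c1ccc(O)cc1 | intermediate
9 | 5,5-dimethylspiro[5.5]undeca-3,7,10-triene-1,9-dione (achiral) | O=C1CC=CC(C)(C)C12C=CC(=O)C=C2 | intermediate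
10 | rac-(3R*,4R*)-4-bromo-5,5-dimethyl-1,9-dioxospiro[5.5]undeca-7,10-dien-3-yl acetate (racemic, Br trans to OAc, one enantiomer drawn) | O=C1C[C@@H](OC(C)=O)[C@H](Br)C(C)(C)C12C=CC(=O)C=C2 | intermediate
11 | (3R,4R)-4-bromo-3-hydroxy-5,5-dimethylspiro[5.5]undeca-7,10-diene-1,9-dione | O=C1C[C@@H](O)[C@H](Br)C(C)(C)C12C=CC(=O)C=C2 | intermediate
12 | (3R,4R)-4-bromo-3-[(tert-butyldimethylsilyl)oxy]-5,5-dimethylspiro[5.5]undeca-7,10-diene-1,9-dione | O=C1C[C@@H](O[Si](C)(C)C(C)(C)C)[C@H](Br)C(C)(C)C12C=CC(=O)C=C2 | intermediate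
13 | (3R,4R,6S)-4-bromo-3-[(tert-butyldimethylsilyl)oxy]-9-{[diethoxy(methyl)silyl]oxy}-5,5-dimethylspiro[5.5]undeca-8,10-dien-1-one (not isolated) | O=C1C[C@@H](O[Si](C)(C)C(C)(C)C)[C@H](Br)C(C)(C)[C@@]12CC=C(O[Si](C)(OCC)OCC)C=C2 | intermediate
14 | (3R,4R,6S)-4-bromo-3-[(tert-butyldimethylsilyl)oxy]-5,5-dimethylspiro[5.5]undec-10-ene-1,9-dione | O=C1C[C@@H](O[Si](C)(C)C(C)(C)C)[C@H](Br)C(C)(C)[C@@]12CCC(=O)C=C2 | intermediate
15 | (3R,4R,6S,10R)-4-bromo-3-[(tert-butyldimethylsilyl)oxy]-10-hydroperoxy-5,5-dimethylspiro[5.5]undecane-1,9-dione (not isolated) | O=C1C[C@@H](O[Si](C)(C)C(C)(C)C)[C@H](Br)C(C)(C)[C@@]12CCC(=O)[C@H](OO)C2 | intermediate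
16 | (3R,4R,6S,10R)-4-bromo-3-[(tert-butyldimethylsilyl)oxy]-10-hydroxy-5,5-dimethylspiro[5.5]undecane-1,9-dione | O=C1C[C@@H](O[Si](C)(C)C(C)(C)C)[C@H](Br)C(C)(C)[C@@]12CCC(=O)[C@H](O)C2 | intermediate
17 | bis(chloromagnesium) alkoxide of (3R,4R,6S,9S,10R)-4-bromo-3-[(tert-butyldimethylsilyl)oxy]-9-(chloromethyl)-9,10-dihydroxy-5,5-dimethylspiro[5.5]undecan-1-one (not isolated) | O=C1C[C@@H](O[Si](C)(C)C(C)(C)C)[C@H](Br)C(C)(C)[C@@]12CC[C@@](O[Mg]Cl)(CCl)[C@H](O[Mg]Cl)C2 | intermediate
18 | (3R,4R,6S,9S,10R)-4-bromo-3-[(tert-butyldimethylsilyl)oxy]-9-(chloromethyl)-5,5-dimethyl-9,10-bis[(trimethylsilyl)oxy]spiro[5.5]undecan-1-one | O=C1C[C@@H](O[Si](C)(C)C(C)(C)C)[C@H](Br)C(C)(C)[C@@]12CC[C@@](O[Si](C)(C)C)(CCl)[C@H](O[Si](C)(C)C)C2 | intermediate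
19 | (3R,4R,6R,9S,10R)-4-bromo-3-[(tert-butyldimethylsilyl)oxy]-9-(chloromethyl)-5,5-dimethyl-1-methylidene-9,10-bis[(trimethylsilyl)oxy]spiro[5.5]undecane | C=C1C[C@@H](O[Si](C)(C)C(C)(C)C)[C@H](Br)C(C)(C)[C@@]12CC[C@@](O[Si](C)(C)C)(CCl)[C@H](O[Si](C)(C)C)C2 | intermediate
20 | (3R,4R,6R,9S,10R)-4-bromo-9-(chloromethyl)-5,5-dimethyl-1-methylidenespiro[5.5]undecane-3,9,10-triol | C=C1C[C@@H](O)[C@H](Br)C(C)(C)[C@@]12CC[C@@](O)(CCl)[C@H](O)C2 | intermediate
21 | (4R,6R,9S)-4-bromo-9-(chloromethyl)-9-hydroxy-5,5-dimethyl-1-methylidenespiro[5.5]undecane-3,10-dione | C=C1CC(=O)[C@H](Br)C(C)(C)[C@@]12CC[C@@](O)(CCl)C(=O)C2 | intermediate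
22 | (3S,4R,6R,9S)-4-bromo-9-(chloromethyl)-3,9-dihydroxy-5,5-dimethyl-1-methylidenespiro[5.5]undecan-10-one (CNP0273087.1) | C=C1C[C@H](O)[C@H](Br)C(C)(C)[C@@]12CC[C@@](O)(CCl)C(=O)C2 | target

**Total step count:** 15. **Longest linear sequence:** 15 steps, from 1.

**Steps most likely to fail**

**Step 9.** The two enone arms may be discriminated too weakly. Hydride transfer to the neopentyl carbon C7 may also be so slow that 1,2-reduction competes.

The fallback sets out from 12, comes back at 16, and replaces steps 9 and 10. Both arms are reduced without selection with [(Ph3P)CuH]6 in toluene. This gives (3R,4R)-4-bromo-3-[(tert-butyldimethylsilyl)oxy]-5,5-dimethylspiro[5.5]undecane-1,9-dione F1, in which C6 is again not stereogenic.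

An L-proline catalysed α-aminoxylation with nitrosobenzene then desymmetrises the C9 ketone. The catalyst fixes the (R) configuration of the new C-O bond. Only at C10 can an (R) C-O bond be equatorial and away from the axial C1, so C6 is set at the same time. The product is (3R,4R,6S,10R)-10-(anilinooxy)-4-bromo-3-[(tert-butyldimethylsilyl)oxy]-5,5-dimethylspiro[5.5]undecane-1,9-dione F2. N-O cleavage with CuSO4 in MeOH leads to 16.

**Step 15.** The C10 ketone may be reduced as well, or bromine may be lost reductively.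

The fallback sets out from 20 and comes back at 22. It never has both ketones in one molecule.

- The cis C9/C10 diol is tied up with 2,2-dimethoxypropane and PPTS as the (3R,4R,6R,9S,10R)-triol 9,10-O-isopropylidene acetal F3.
- IBX gives the (4R,6R,9S,10R)-3-oxo acetal F4.
- NaBH4 at −78 °C gives the (3S,4R,6R,9S,10R)-cis-bromohydrin acetal F5.
- Aqueous acetic acid frees (3S,4R,6R,9S,10R)-4-bromo-9-(chloromethyl)-5,5-dimethyl-1-methylidenespiro[5.5]undecane-3,9,10-triol F6.
- The chemoselective vicinal-diol oxidation with [(neocuproine)Pd(OAc)]2(OTf)2 and benzoquinone in aqueous MeCN converts only the C10 carbinol and gives 22.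

**Step 7.** Acyl transfer on the bulky spirocyclic ester may be slow or poorly enantioselective.

The fallback sets out from 9, comes back at 14, and replaces steps 6 to 9, so that no kinetic resolution is needed. The achiral trienedione is desymmetrised first under the conditions of step 9, with pure catalyst control and the ligand enantiomer chosen for the (6S)-enone. This gives (6S)-5,5-dimethylspiro[5.5]undeca-3,10-diene-1,9-dione F7.

NBS in aqueous acetone then gives two trans-bromohydrins that are now diastereomers and are parted by chromatography. They are (3R,4R,6S)-4-bromo-3-hydroxy-5,5-dimethylspiro[5.5]undec-10-ene-1,9-dione F8, which is carried on, and its (3S,4S,6S)-isomer F9. TBSOTf and 2,6-lutidine convert F8 into 14.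

**Further compounds**

F1 | step 9 | (3R,4R)-4-bromo-3-[(tert-butyldimethylsilyl)oxy]-5,5-dimethylspiro[5.5]undecane-1,9-dione | O=C1C[C@@H](O[Si](C)(C)C(C)(C)C)[C@H](Br)C(C)(C)C12CCC(=O)CC2
F2 | step 9 | (3R,4R,6S,10R)-10-(anilinooxy)-4-bromo-3-[(tert-butyldimethylsilyl)oxy]-5,5-dimethylspiro[5.5]undecane-1,9-dione | O=C1C[C@@H](O[Si](C)(C)C(C)(C)C)[C@H](Br)C(C)(C)[C@@]12CCC(=O)[C@H](ONc3ccccc3)C2
F3 | step 15 | (3R,4R,6R,9S,10R)-triol 9,10-O-isopropylidene acetal | C=C1C[C@@H](O)[C@H](Br)C(C)(C)[C@@]12CC[C@]3(CCl)OC(C)(C)O[C@@H]3C2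
F4 | step 15 | (4R,6R,9S,10R)-3-oxo 9,10-O-isopropylidene acetal | C=C1CC(=O)[C@H](Br)C(C)(C)[C@@]12CC[C@]3(CCl)OC(C)(C)O[C@@H]3C2
F5 | step 15 | (3S,4R,6R,9S,10R)-cis-bromohydrin 9,10-O-isopropylidene acetal | C=C1C[C@H](O)[C@H](Br)C(C)(C)[C@@]12CC[C@]3(CCl)OC(C)(C)O[C@@H]3C2
F6 | step 15 | (3S,4R,6R,9S,10R)-4-bromo-9-(chloromethyl)-5,5-dimethyl-1-methylidenespiro[5.5]undecane-3,9,10-triol | C=C1C[C@H](O)[C@H](Br)C(C)(C)[C@@]12CC[C@@](O)(CCl)[C@H](O)C2
F7 | step 7 | (6S)-5,5-dimethylspiro[5.5]undeca-3,10-diene-1,9-dione | O=C1CC=CC(C)(C)[C@@]12CCC(=O)C=C2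
F8 | step 7 | (3R,4R,6S)-4-bromo-3-hydroxy-5,5-dimethylspiro[5.5]undec-10-ene-1,9-dione | O=C1C[C@@H](O)[C@H](Br)C(C)(C)[C@@]12CCC(=O)C=C2
F9 | step 7 | (3S,4S,6S)-4-bromo-3-hydroxy-5,5-dimethylspiro[5.5]undec-10-ene-1,9-dione | O=C1C[C@H](O)[C@@H](Br)C(C)(C)[C@@]12CCC(=O)C=C2
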